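44.3% of target after 2.00 min in the teal run is a reading from which this flask can be reckoned.

common to all: starting material 48 mM; gas 3.4 mM (held)
- teal: enzyme 6.7 µM; run made earlier
- ochre: enzyme 11 µM; run made earlier
- flask: enzyme 4.8 µM; time 6.0 min

- teal (time / min: target / %, starting material / %): 0.500: 13.3, 87.6; 0.833: 18.7, 80.8; 1.33: 29.8, 69.5; 2.00: 44.3, 54.6; 4.00: 85.9, 13.8; 6.00: 101.2, 0
- ochre (time / min: target / %, starting material / %): 1.00: 35.5, 63.2; 2.00: 71.0, 28.6; 3.00: 97.7, 3.2; 4.00: 99.7, 0.1; 5.00: 98.2, 0.4; 6.00: 101.1, 0.3

(standard deviation of a reading: 1 percentage point)

- at the start none of the gas is in solution

* amount of target at 6.0 min, in percent of the starting material charged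
* the change that raises the amount of target at 6.0 min, in percent of the starting material charged most ("none" if none brings more than 2 percentage points) (birch / larch / oak / none)
* amount of target at 6.0 min, in percent of the starting material charged, after oak

- birch: doubling the amount of enzyme, all else as stated
- larch: doubling the transfer coefficient of the gas, all else as stated
- oak: doubling the saturation concentration of gas, all else as stated

Teal and the flask carry the same charge of starting material and the same held gas, and they differ in enzyme. Early on, the target readings of both earlier runs lie close to a straight line, as those of a reaction zero order in starting material do. The slope per amount of enzyme is therefore worth naming: the turnover (the apparent turnover number), target made per minute per enzyme present, 1590 /min from teal. Ochre's reading at 2.00 min gives 1550 /min.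

Dividing the charge by turnover times enzyme gives a clearing time. For teal it is 4.51 min, and teal reads 101.2% of target at its last reading because that clearing time is shorter than its 6.00 min. For the flask it is 6.30 min, longer than the 6.0 min allowed, so the line gives 95.2%.

That first answer sits where the line bends: teal at 4.00 min reads 85.9%, and its line says 88.7%. So go round again. Teal reaches the flask's enzyme-minutes at 4.30 min, and running on from that reading along the line gives 92.5%, still somewhat high. Birch cuts the clearing time to 3.15 min, inside the time allowed.

The forecast gives 90%, lower than this reckoning, names birch as the best change and puts oak at 96%, with the caution “The runs never varied gas concentration”.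

The flask gives 90.3%; birch gains 9.7 percentage points, and oak brings 95.8%.

    starting material + enzyme ⇌ starting complex (K = 19.0 /M, k = 1.30 × 10⁵ /M/s)
    second substrate + starting complex ⇌ ternary complex (K = 12000 /M, k = 3.80 × 10⁵ /M/s)
    ternary complex → enzyme + target (k = 30.0 /s)
    gas ⇌ second substrate, rate k4*(csat - [second substrate]) (kL = 4.80 /s)

In the flask the ternary complex holds 86.3% of the enzyme at 3.00 min and 61.1% at 6.00 min. The turnover predicts 47.6% of target at 3.00 min, and the flask holds 47.9%. In the neighbour charged with 120 mM of starting material, the same turnover gives 38.1% of its charge over 6.0 min, and that neighbour holds 40.1% of target.

(Readings and results are calculated with constants of no real substance, and the scatter is random.)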